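**Plan**

Unit 1 is the 5-hydroxy-7-methoxyflavanone (unprimed atoms); unit 2 is the flavanone carrying the 4-hydroxyphenyl ring (double-primed atoms). Flavanone locants are also used for the open-chain precursors.

1. Cuts: first the two peri O-methyl ethers and the benzyl ether (protecting groups); then the aryl ether bonds O1''–C8a'' and O1–C8a of both dihydropyranone rings, back to an open-chain dibromo tetraol; then C2–C3 and C2''–C3'' (two aldol condensations), the diaryl ether C6''–O–C4' (SNAr) and the two acetyl–arene bonds (Friedel–Crafts).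
2. Forward: ring A of unit 2 is acetylated, condensed to the first chalcone, O-arylated with 4-fluorobenzaldehyde and condensed with the ring A ketone of unit 1 to a bis-chalcone; one copper-catalysed operation then closes ring C of unit 2 and ring C of unit 1 together, and the C4 carbonyl groups and free phenols are restored last.
3. Stereochemistry: both S centres come from one catalyst-controlled twofold conjugate borylation of the bis-chalcone (C–B oxidised with retention); the ring closure breaks only O–H and C–Br bonds, and no strong base is used once the carbonyl groups are back.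
4. Enabling feature: in each unit O1 joins the benzylic carbon C2 to C8a, the ring A carbon ortho to C4a that bears no oxygen of its own. C8a'' lies para to the C6'' ether oxygen, so it is the brominated carbon of 4-bromo-2,6-dimethoxyphenol. With C4 and C4'' held as carbinols, only the C2-type hydroxyl can reach C8a through a six-membered ring, and retro-aldol and chalcone pathways are closed.

Key step: step 7

Assumption: the (R,S) ferrocenyl diphosphine named in step 6 is taken to deliver boron to the Si face of each β-carbon (S boronates); if a model chalcone shows the opposite sense, its mirror image is used.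

**Route**

Step 1
Reactants: 1 4-bromo-2,6-dimethoxyphenol
Product: 2 3-acetyl-4-bromo-2,6-dimethoxyphenyl acetate
Conditions: Ac2O (3 equiv), TfOH (cat.), MeNO2, 0 °C to rt
Reagents that add atoms: acetic anhydride, CC(=O)OC(C)=O
Why: After O-acetylation, Friedel–Crafts acylation can only occur at the two equivalent free positions (ortho to one methoxy group and para to the other), which puts the acetyl carbon (future C4'') next to the bromine-bearing carbon (future C8a'') and leaves bromine para to the oxygen that becomes the C6'' ether oxygen.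

Step 2
Reactants: 2 3-acetyl-4-bromo-2,6-dimethoxyphenyl acetate; 3 4-(benzyloxy)benzaldehyde
Product: 5 (2E)-3-[4-(benzyloxy)phenyl]-1-(6-bromo-3-hydroxy-2,4-dimethoxyphenyl)prop-2-en-1-one, via phenol ketone 4 (not isolated)
Conditions: aq. KOH (excess), EtOH, rt; then dilute HCl
Reagents that add atoms: none
Why: Hydroxide cleaves the aryl acetate and the freed methyl ketone undergoes Claisen–Schmidt condensation with the non-enolisable aldehyde to the E-enone, while the methyl ether on the future C5'' oxygen prevents a 2'-hydroxychalcone from closing the wrong dihydropyranone.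

Step 3
Reactants: 5 (2E)-3-[4-(benzyloxy)phenyl]-1-(6-bromo-3-hydroxy-2,4-dimethoxyphenyl)prop-2-en-1-one; 6 4-fluorobenzaldehyde
Product: 7 4-{3-[(2E)-3-(4-(benzyloxy)phenyl)prop-2-enoyl]-4-bromo-2,6-dimethoxyphenoxy}benzaldehyde
Conditions: K2CO3, DMAc, 100 °C
Reagents that add atoms: none
Why: Nucleophilic aromatic substitution (SNAr) of the fluoride para to the formyl group by the di-ortho-methoxy phenoxide should form the C6''–O–C4' diaryl ether, and because the methyl ketone is already consumed the new aldehyde has no aldol partner in its own molecule.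

Step 4
Reactants: 8 1-bromo-3,5-dimethoxybenzene
Product: 9 1-(2-bromo-4,6-dimethoxyphenyl)ethanone
Conditions: Ac2O (1.5 equiv), TfOH (cat.), MeNO2, 0 °C to rt
Reagents that add atoms: acetic anhydride, CC(=O)OC(C)=O
Why: Friedel–Crafts acylation should prefer C2 (ortho to one methoxy group and para to the other, next to bromine) over C4 between the two methoxy groups, as electrophiles do with 1,3-dimethoxyarenes, giving the ring A ketone of unit 1 with bromine on the future C8a.

Step 5
Reactants: 7 4-{3-[(2E)-3-(4-(benzyloxy)phenyl)prop-2-enoyl]-4-bromo-2,6-dimethoxyphenoxy}benzaldehyde; 9 1-(2-bromo-4,6-dimethoxyphenyl)ethanone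
Product: 10 open-chain bis-chalcone (both enones E; full name in the compound list)
Conditions: aq. KOH (cat.), EtOH/THF, rt
Reagents that add atoms: none
Why: Claisen–Schmidt condensation between the only methyl ketone and the only aldehyde present should give the second E-enone.

Step 6
Reactants: 10 open-chain bis-chalcone
Product: 13 (1S)-1-[4-(benzyloxy)phenyl]-3-[6-bromo-3-(4-{(1S)-3-(2-bromo-4,6-dimethoxyphenyl)-1,3-dihydroxypropyl}phenoxy)-2,4-dimethoxyphenyl]propane-1,3-diol (epimers at both C4-type carbinols), via bis(boryl ketone) 11 (not isolated), via bis(boryl alcohol) 12 (not isolated)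
Conditions: B2pin2 (2.4 equiv), CuCl (10 mol %), NaOtBu (10 mol %), (R)-1-[(S)-2-(diphenylphosphino)ferrocenyl]ethyldicyclohexylphosphine (12 mol %), MeOH (5 equiv), THF, rt; then NaBH4, MeOH, 0 °C; then aq. NaOH, H2O2, 0 °C to rt
Reagents that add atoms: bis(pinacolato)diboron, CC1(C)OB(OC1(C)C)B1OC(C)(C)C(C)(C)O1 (boron and pinacol carried in 11 and 12 only); hydrogen peroxide, OO (oxygen atoms of the two C2-type hydroxyl groups of 13)
Why: Catalyst-controlled conjugate addition of a copper boryl species to the Si face of each enone β-carbon (asymmetric β-borylation) sets the future C2 and C2'' as S boronates, borohydride then reduces both ketones without stereocontrol, and alkaline peroxide oxidises the C–B bonds with retention, so that a free β-hydroxy ketone never appears.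

Step 7
Reactants: 13 dibromo tetraol
Product: 14 (2S)-2-{4-[((2S)-2-[4-(benzyloxy)phenyl]-4-hydroxy-5,7-dimethoxy-3,4-dihydro-2H-chromen-6-yl)oxy]phenyl}-5,7-dimethoxy-3,4-dihydro-2H-chromen-4-ol (epimers at both C4-type carbinols)
Conditions: CuI (20 mol %), 3,4,7,8-tetramethyl-1,10-phenanthroline (40 mol %), Cs2CO3 (4 equiv), toluene (0.02 M), 110 °C, N2
Reagents that add atoms: none
Why: With Cs2CO3 each C2-type carbinol forms a copper alkoxide, the neighbouring C8a–Br bond adds oxidatively and C(aryl)–O reductive elimination closes the ring, so the O1''–C8a'' bond of unit 2 and the O1–C8a bond of unit 1 are formed in the same operation (twofold intramolecular Ullmann-type etherification). The closest known reaction type is the copper- or palladium-catalysed cyclisation of enantioenriched 1-aryl-3-(2-bromoaryl)propan-1-ols to 2-arylchromans (flavans), which proceeds with retention. Each dihydropyran ring closes in a formal 6-exo sense through a seven-membered aryl-copper alkoxide chelate. No new stereocentre is formed: C2 and C2'' keep the S configuration from step 6 because only O–H and C–Br bonds are broken, and the uncontrolled C4 and C4'' carbinol centres are erased in step 8. The step needs chemoselectivity between the two kinds of hydroxyl and freedom from base-induced cleavage: only the C2-type hydroxyl can reach C8a through a six-membered ring (the C4-type hydroxyl would have to form a four-membered benzoxete), and because C4 is held at the alcohol oxidation level neither retro-aldol cleavage nor dehydration to a chalcone nor flavanone ring opening can occur under the hot carbonate conditions. High dilution should suppress intermolecular etherification.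

Step 8
Reactants: 14 bis(flavan-4-ol)
Product: 15 (2S)-2-{4-[((2S)-2-[4-(benzyloxy)phenyl]-5,7-dimethoxy-4-oxo-3,4-dihydro-2H-chromen-6-yl)oxy]phenyl}-5,7-dimethoxy-2,3-dihydro-4H-chromen-4-one
Conditions: DMP (3 equiv), pyridine, CH2Cl2, 0 °C to rt
Reagents that add atoms: none
Why: Dess–Martin oxidation of the two benzylic C4-type alcohols converges all C4 epimers to the bis-flavanone under buffered, non-basic conditions, and C2 and C2'' are not α to the new carbonyl groups and stay untouched.

Step 9
Reactants: 15 bis-flavanone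
Product: 16 7,7''-di-O-methyltetrahydrohinokiflavone, (2S,2''S)
Conditions: BCl3 (6 equiv), C6HMe5 (3 equiv), CH2Cl2, −78 to 0 °C; then H2O
Reagents that add atoms: none
Why: Boron chelation between each C4 carbonyl and its peri methoxy group directs cleavage to the 5- and 5''-O-methyl ethers only (chelation-controlled demethylation, the 7- and 7''-methoxy groups lacking this assistance), and the benzyl ether is cleaved in the same flask with pentamethylbenzene as benzyl cation scavenger, the low temperature being chosen to leave C2 and C2'' untouched.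

**Compound list**

1 | 4-bromo-2,6-dimethoxyphenol | COc1cc(Br)cc(OC)c1O | starting material
2 | 3-acetyl-4-bromo-2,6-dimethoxyphenyl acetate | CC(=O)Oc1c(OC)cc(Br)c(C(C)=O)c1OC | intermediate
3 | 4-(benzyloxy)benzaldehyde | O=Cc1ccc(OCc2ccccc2)cc1 | starting material
4 | 1-(6-bromo-3-hydroxy-2,4-dimethoxyphenyl)ethanone (potassium phenoxide in the flask, not isolated) | CC(=O)c1c(Br)cc(OC)c(O)c1OC | intermediate
5 | (2E)-3-[4-(benzyloxy)phenyl]-1-(6-bromo-3-hydroxy-2,4-dimethoxyphenyl)prop-2-en-1-one | O=C(/C=C/c1ccc(OCc2ccccc2)cc1)c1c(Br)cc(OC)c(O)c1OC | intermediate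
6 | 4-fluorobenzaldehyde | O=Cc1ccc(F)cc1 | starting material
7 | 4-{3-[(2E)-3-(4-(benzyloxy)phenyl)prop-2-enoyl]-4-bromo-2,6-dimethoxyphenoxy}benzaldehyde | O=Cc1ccc(Oc2c(OC)cc(Br)c(C(=O)/C=C/c3ccc(OCc4ccccc4)cc3)c2OC)cc1 | intermediate
8 | 1-bromo-3,5-dimethoxybenzene | COc1cc(Br)cc(OC)c1 | starting material
9 | 1-(2-bromo-4,6-dimethoxyphenyl)ethanone | CC(=O)c1c(Br)cc(OC)cc1OC | intermediate
10 | (2E)-3-[4-(benzyloxy)phenyl]-1-[6-bromo-3-(4-{(1E)-3-(2-bromo-4,6-dimethoxyphenyl)-3-oxoprop-1-en-1-yl}phenoxy)-2,4-dimethoxyphenyl]prop-2-en-1-one | COc1cc(Br)c(C(=O)/C=C/c2ccc(Oc3c(OC)cc(Br)c(C(=O)/C=C/c4ccc(OCc5ccccc5)cc4)c3OC)cc2)c(OC)c1 | intermediate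
11 | (3S)-3-[4-(benzyloxy)phenyl]-1-[6-bromo-3-(4-{(1S)-3-(2-bromo-4,6-dimethoxyphenyl)-3-oxo-1-(pinacolatoboryl)propyl}phenoxy)-2,4-dimethoxyphenyl]-3-(pinacolatoboryl)propan-1-one (not isolated) | COc1cc(Br)c(C(=O)C[C@H](B2OC(C)(C)C(C)(C)O2)c2ccc(Oc3c(OC)cc(Br)c(C(=O)C[C@H](B4OC(C)(C)C(C)(C)O4)c4ccc(OCc5ccccc5)cc4)c3OC)cc2)c(OC)c1 | intermediate
12 | the bis(γ-boryl alcohol) from 11 with both ketones reduced to carbinols, S at both boron-bearing carbons, epimers at both carbinols (not isolated) | COc1cc(Br)c(C(O)C[C@H](B2OC(C)(C)C(C)(C)O2)c2ccc(Oc3c(OC)cc(Br)c(C(O)C[C@H](B4OC(C)(C)C(C)(C)O4)c4ccc(OCc5ccccc5)cc4)c3OC)cc2)c(OC)c1 | intermediate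
13 | (1S)-1-[4-(benzyloxy)phenyl]-3-[6-bromo-3-(4-{(1S)-3-(2-bromo-4,6-dimethoxyphenyl)-1,3-dihydroxypropyl}phenoxy)-2,4-dimethoxyphenyl]propane-1,3-diol, epimers at both C4-type carbinols | COc1cc(Br)c(C(O)C[C@H](O)c2ccc(Oc3c(OC)cc(Br)c(C(O)C[C@H](O)c4ccc(OCc5ccccc5)cc4)c3OC)cc2)c(OC)c1 | intermediate
14 | (2S)-2-{4-[((2S)-2-[4-(benzyloxy)phenyl]-4-hydroxy-5,7-dimethoxy-3,4-dihydro-2H-chromen-6-yl)oxy]phenyl}-5,7-dimethoxy-3,4-dihydro-2H-chromen-4-ol, epimers at both C4-type carbinols | COc1cc(OC)c2c(c1)O[C@H](c1ccc(Oc3c(OC)cc4c(c3OC)C(O)C[C@@H](c3ccc(OCc5ccccc5)cc3)O4)cc1)CC2O | intermediate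
15 | (2S)-2-{4-[((2S)-2-[4-(benzyloxy)phenyl]-5,7-dimethoxy-4-oxo-3,4-dihydro-2H-chromen-6-yl)oxy]phenyl}-5,7-dimethoxy-2,3-dihydro-4H-chromen-4-one | COc1cc(OC)c2c(c1)O[C@H](c1ccc(Oc3c(OC)cc4c(c3OC)C(=O)C[C@@H](c3ccc(OCc5ccccc5)cc3)O4)cc1)CC2=O | intermediate
16 | 7,7''-di-O-methyltetrahydrohinokiflavone, (2S,2''S) | COc1cc(O)c2c(c1)O[C@H](c1ccc(Oc3c(OC)cc4c(c3O)C(=O)C[C@@H](c3ccc(O)cc3)O4)cc1)CC2=O | target

**Step count and risks**

Total steps: 9. Longest linear sequence: 8 (steps 1, 2, 3, 5, 6, 7, 8, 9).

Three steps most likely to fail: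

1. Step 7. What may go wrong: hydrodebromination of the electron-rich aryl bromides by hydride transfer from a copper-bound secondary alkoxide, or a stalled second ring closure. The fallback sets out from 12 and comes back at 14. Compound 12 is isolated after the borohydride stage and its two C4-type hydroxyl groups are silylated (TBSOTf, 2,6-lutidine) to the bis(silyl ether) boronate F1. NaOH/H2O2 then gives the C4-protected diol F2, whose only free hydroxyl groups are the two C2-type carbinols. Palladium-catalysed intramolecular etherification (Pd(OAc)2, 2-(di-tert-butylphosphino)-1,1'-binaphthyl, Cs2CO3, toluene, 80 °C), a known route from such bromoaryl propanols to flavans with retention, should close both rings to the bis(4-silyloxyflavan) F3; the silyl ethers prevent β-hydride loss from a C4 alkoxide on palladium. TBAF in THF returns 14.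

2. Step 6. What may go wrong: poor facial selectivity or incomplete conversion in the conjugate borylation of the two hindered enones. The fallback sets out from 10 and comes back at 13. Juliá–Colonna epoxidation with poly-D-leucine (urea–H2O2, DBU, THF) should give the bis(epoxy ketone) F4 with the (αS,βR) configuration at each oxirane, which is the same spatial arrangement at the β-carbon as the S carbinols of 13. Reductive opening at the α-carbon with (PhSe)2/NaBH4 in EtOH keeps the β-C–O bond, and excess NaBH4 in the same flask reduces the two ketones to give 13.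

3. Step 9. What may go wrong: Lewis-acid-assisted opening of a dihydropyranone ring at C2–O1 with loss of configuration, or cleavage of a 7-methoxy group. The fallback sets out from 15 and comes back at 16. Hydrogenolysis (H2, palladium on carbon (Pd/C), EtOAc) removes the benzyl group under neutral conditions to give the phenol F5. The two peri methoxy groups are then cleaved with MgI2·OEt2 in toluene/THF at 50 °C, where a magnesium chelate to each C4 carbonyl directs iodide to the 5- and 5''-O-methyl groups only, giving 16.

**Further compounds**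

F1 | step 7 | bis(tert-butyldimethylsilyl ether) of 12 at both C4-type carbinols, both pinacol boronates retained, S at both boron-bearing carbons | COc1cc(Br)c(C(O[Si](C)(C)C(C)(C)C)C[C@H](B2OC(C)(C)C(C)(C)O2)c2ccc(Oc3c(OC)cc(Br)c(C(O[Si](C)(C)C(C)(C)C)C[C@H](B4OC(C)(C)C(C)(C)O4)c4ccc(OCc5ccccc5)cc4)c3OC)cc2)c(OC)c1
F2 | step 7 | bis(tert-butyldimethylsilyl ether) of 13 at both C4-type carbinols, both C2-type carbinols free and S | COc1cc(Br)c(C(O[Si](C)(C)C(C)(C)C)C[C@H](O)c2ccc(Oc3c(OC)cc(Br)c(C(O[Si](C)(C)C(C)(C)C)C[C@H](O)c4ccc(OCc5ccccc5)cc4)c3OC)cc2)c(OC)c1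
F3 | step 7 | bis(tert-butyldimethylsilyl ether) of 14 at both C4-type carbinols, (2S,2''S) | COc1cc(OC)c2c(c1)O[C@H](c1ccc(Oc3c(OC)cc4c(c3OC)C(O[Si](C)(C)C(C)(C)C)C[C@@H](c3ccc(OCc5ccccc5)cc3)O4)cc1)CC2O[Si](C)(C)C(C)(C)C
F4 | step 6 | bis(trans-epoxy ketone) of 10, (αS,βR) at each oxirane | COc1cc(Br)c(C(=O)[C@H]2O[C@@H]2c2ccc(Oc3c(OC)cc(Br)c(C(=O)[C@H]4O[C@@H]4c4ccc(OCc5ccccc5)cc4)c3OC)cc2)c(OC)c1
F5 | step 9 | 4'''-O-debenzylated 15, i.e. 5,5'',7,7''-tetra-O-methyltetrahydrohinokiflavone, (2S,2''S) | COc1cc(OC)c2c(c1)O[C@H](c1ccc(Oc3c(OC)cc4c(c3OC)C(=O)C[C@@H](c3ccc(O)cc3)O4)cc1)CC2=O
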